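**Plan**
- The target is a meso oxolane (2R,3R,4S,5S): 2,5-cis aryl groups, 3,4-cis aroyl groups, each aroyl trans to the aryl on the neighbouring carbon. The retrosynthesis cuts the ring at C3–C4 and O1–C5, and the C3 aroyl group at its CO–aryl bond.
- Enabling feature: O1–C2(aryl)–C3(carbonyl) of the oxolane is the enol of a 3-aryl-3-oxopropanoate, and C4(aroyl)–C5(aryl) is the C=C bond of the chalcone isoliquiritigenin.
- Forward: the keto ester and the chalcone triacetate are made separately. Mn(OAc)3 joins them and closes the only ring as a 4,5-dihydrofuran. C2=C3 is then reduced, the C3 ester becomes an acid and then the second aryl ketone, and the phenols are released.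
- Stereochemistry: C4/C5 trans from the ring closure; C2 from hydride delivery to the oxocarbenium ion (2,5-cis); C3 last, by base equilibration.
- Protecting groups: acetates on every phenol that passes through the acidic steps, because they make the aryl ketone and the benzylic C–O bonds electron-poor. The C3 ester is benzyl (cleaved by hydrogen). Benzyl ethers are used only on the ring introduced last.

Key step: step 4

Remark: the target has a mirror plane through O1 and the midpoint of C3–C4, so chiral intermediates are made as racemates; starred descriptors and SMILES show one enantiomer only to fix the relative configuration.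

**Step 1**
Reactants: 1 4-acetoxybenzoyl chloride; 2 Meldrum's acid (2,2-dimethyl-1,3-dioxane-4,6-dione)
Product: 4 benzyl 3-(4-acetoxyphenyl)-3-oxopropanoate, via acyl Meldrum's acid 3 (not isolated)
Conditions: pyridine, CH2Cl2, 0 °C→rt; aq. HCl wash, concentrate; BnOH, toluene, reflux
Reagents that add atoms: benzyl alcohol, OCc1ccccc1
Why: Pyridine-mediated C-acylation of Meldrum's acid and thermolysis of the adduct with benzyl alcohol (acylketene trapping with loss of acetone and CO2, the Oikawa–Yonemitsu beta-keto ester synthesis) use no strong base, so the aryl acetate should survive.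

**Step 2**
Reactants: 5 2',4'-dihydroxyacetophenone; 6 4-hydroxybenzaldehyde
Product: 7 isoliquiritigenin [(E)-1-(2,4-dihydroxyphenyl)-3-(4-hydroxyphenyl)prop-2-en-1-one]
Conditions: BF3·OEt2, 1,4-dioxane, rt
Reagents that add atoms: none
Why: Acid-promoted Claisen–Schmidt (crossed aldol) condensation of the methyl ketone with the non-enolisable aldehyde is chosen over hydroxide because no phenoxide forms to deactivate either partner, and dehydration under thermodynamic control should give the E alkene.

**Step 3**
Reactants: 7 isoliquiritigenin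
Product: 8 isoliquiritigenin triacetate [(E)-1-(2,4-diacetoxyphenyl)-3-(4-acetoxyphenyl)prop-2-en-1-one]
Conditions: Ac2O, pyridine, DMAP (cat.), CH2Cl2, 0 °C→rt
Reagents that add atoms: acetic anhydride, CC(=O)OC(C)=O
Why: DMAP-catalysed O-acetylation should cap all three phenols, the hydrogen-bonded 2'-hydroxyl included, with groups that are inert in acetic and trifluoroacetic acid and that make the ketone and the future benzylic C–O bonds electron-poor.

**Step 4**
Reactants: 4 benzyl 3-(4-acetoxyphenyl)-3-oxopropanoate; 8 isoliquiritigenin triacetate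
Product: 9 benzyl (4S*,5S*)-4-(2,4-diacetoxybenzoyl)-2,5-bis(4-acetoxyphenyl)-4,5-dihydrofuran-3-carboxylate (4,5-trans)
Conditions: Mn(OAc)3·2H2O (2.5 equiv), AcOH, 70 °C, N2
Reagents that add atoms: none
Why: Mn(OAc)3 converts 4 into its trivalent manganese enolate, which gives the electrophilic alpha-radical; this adds to the alpha-carbon of enone 8 (C3–C4 bond), and the resulting benzylic radical is oxidised by a second equivalent of Mn(OAc)3 to the cation, which the ketone enol oxygen captures (O1–C5 bond). The closest known reaction type is the Mn(OAc)3-mediated oxidative addition of 1,3-dicarbonyl compounds to cinnamoyl-type alkenes, which gives trans-4,5-dihydrofurans. The single ring closes by O-alkylation of the enol at the cationic carbon, a five-membered (5-enolendo) closure through the in-plane lone pair of oxygen. C4 and C5 are set together in this closure: the C4 aroyl and C5 aryl groups take opposite faces to avoid eclipsing, and C4–H, alpha to the ketone, can still equilibrate in hot acetic acid, so the trans isomer should result. The step needs attack at the enone alpha-carbon and closure by the ketone rather than the ester oxygen; the first is secured by polarity matching and by the aryl-stabilised radical that this attack leaves, the second by the far higher enol content and nucleophilicity of the aryl ketone, so that a keto ester should give one dihydrofuran where a diketone could give two.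

**Step 5**
Reactants: 9 benzyl (4S*,5S*)-4-(2,4-diacetoxybenzoyl)-2,5-bis(4-acetoxyphenyl)-4,5-dihydrofuran-3-carboxylate
Product: 10 benzyl (2R*,3S*,4S*,5S*)-4-(2,4-diacetoxybenzoyl)-2,5-bis(4-acetoxyphenyl)oxolane-3-carboxylate (2,3-cis; 3,4-trans; 4,5-trans; 2,5-cis)
Conditions: Et3SiH (5 equiv), CF3CO2H/CH2Cl2 (1:2), 0 °C→rt
Reagents that add atoms: none
Why: In this ionic hydrogenation (Kursanov–Parnes reduction) of an ester-conjugated enol ether, reversible protonation at C3 should give the oxocarbenium ion with the ester trans to the C4 aroyl group, and Et3SiH should deliver hydride to C2 anti to that ester, which places the C2 aryl group cis to the C5 aryl group (the other face would crowd aryl, ester and aroyl on one side), while the acetoxy groups keep the hindered aryl ketone and the benzylic C–O bonds from ionising.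

**Step 6**
Reactants: 10 benzyl (2R*,3S*,4S*,5S*)-4-(2,4-diacetoxybenzoyl)-2,5-bis(4-acetoxyphenyl)oxolane-3-carboxylate
Product: 11 (2R*,3S*,4S*,5S*)-4-(2,4-diacetoxybenzoyl)-2,5-bis(4-acetoxyphenyl)oxolane-3-carboxylic acid
Conditions: H2 (1 atm), Pd/C (10 % palladium on carbon), EtOAc, rt
Reagents that add atoms: none
Why: Hydrogenolysis of the benzyl ester is far faster than cleavage of the acetoxy-deactivated benzylic C–O bonds of the ring or reduction of the electron-poor aryl ketone, so the free C3 acid should form with all stereocentres untouched.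

**Step 7**
Reactants: 12 4-bromoresorcinol
Product: 13 1-bromo-2,4-bis(benzyloxy)benzene
Conditions: BnBr, K2CO3, DMF, rt→50 °C
Reagents that add atoms: benzyl bromide, BrCc1ccccc1
Why: Williamson etherification of both phenols with benzyl bromide.

**Step 8**
Reactants: 11 (2R*,3S*,4S*,5S*)-4-(2,4-diacetoxybenzoyl)-2,5-bis(4-acetoxyphenyl)oxolane-3-carboxylic acid; 13 1-bromo-2,4-bis(benzyloxy)benzene
Product: 17 (2R*,3S*,4S*,5S*)-3-[2,4-bis(benzyloxy)benzoyl]-4-(2,4-diacetoxybenzoyl)-2,5-bis(4-acetoxyphenyl)oxolane, via acid chloride 14 (not isolated), via aryllithium 15 (not isolated), via arylzinc chloride 16 (not isolated)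
Conditions: 11, (COCl)2, DMF (cat.), CH2Cl2, 0 °C→rt, evaporate; 13, n-BuLi, THF, −78 °C, then ZnCl2, −78→0 °C; combine, Pd(PPh3)4 (5 mol %), THF, 0 °C→rt
Reagents that add atoms: none
Why: Acid chloride formation, bromine–lithium exchange with transmetalation to zinc, and Negishi acylation under zerovalent palladium catalysis should join the second aryl ketone, because an arylzinc chloride does not add to ketones or aryl acetates and only the acid chloride couples; C3 should be retained, and its configuration is reset in step 9 in any case.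

**Step 9**
Reactants: 17 (2R*,3S*,4S*,5S*)-3-[2,4-bis(benzyloxy)benzoyl]-4-(2,4-diacetoxybenzoyl)-2,5-bis(4-acetoxyphenyl)oxolane
Product: 18 (2R*,3R*,4S*,5S*)-3-[2,4-bis(benzyloxy)benzoyl]-4-(2,4-dihydroxybenzoyl)-2,5-bis(4-hydroxyphenyl)oxolane (2,3-trans; 3,4-cis; 4,5-trans)
Conditions: K2CO3, MeOH/THF, rt→40 °C, Ar; aq. NH4Cl
Reagents that add atoms: none
Why: Carbonate-mediated methanolysis removes the four aryl acetates, and continued exposure to base should epimerise C3 through its enolate (C4 stops enolising once its aroyl ring is a phenoxide) towards the isomer in which each aroyl group is trans to the aryl group on the neighbouring carbon, the directly bonded aryl ring being the more demanding cis partner; this sets the last stereocentre under thermodynamic control.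

**Step 10**
Reactants: 18 (2R*,3R*,4S*,5S*)-3-[2,4-bis(benzyloxy)benzoyl]-4-(2,4-dihydroxybenzoyl)-2,5-bis(4-hydroxyphenyl)oxolane
Product: 19 [(2R,3R,4S,5S)-2,5-bis(4-hydroxyphenyl)oxolane-3,4-diyl]bis[(2,4-dihydroxyphenyl)methanone] (meso; CNP0237262.1)
Conditions: H2 (1 atm), Pd/C (10 % palladium on carbon), EtOAc/MeOH, rt
Reagents that add atoms: none
Why: Hydrogenolysis of the two aryl benzyl ethers is much faster than cleavage of the ring benzylic C–O bonds or reduction of the hydrogen-bonded aryl ketones and should release the meso target under neutral conditions.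

**Compound list**
1 | 4-acetoxybenzoyl chloride | CC(=O)Oc1ccc(cc1)C(Cl)=O | starting material
2 | Meldrum's acid (2,2-dimethyl-1,3-dioxane-4,6-dione) | CC1(C)OC(=O)CC(=O)O1 | starting material
3 | 5-[(4-acetoxyphenyl)(hydroxy)methylidene]-2,2-dimethyl-1,3-dioxane-4,6-dione (acyl Meldrum's acid, not isolated) | CC(=O)Oc1ccc(cc1)C(O)=C1C(=O)OC(C)(C)OC1=O | intermediate
4 | benzyl 3-(4-acetoxyphenyl)-3-oxopropanoate | CC(=O)Oc1ccc(cc1)C(=O)CC(=O)OCc1ccccc1 | intermediate
5 | 2',4'-dihydroxyacetophenone | CC(=O)c1ccc(O)cc1O | starting material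
6 | 4-hydroxybenzaldehyde | O=Cc1ccc(O)cc1 | starting material
7 | isoliquiritigenin | O=C(/C=C/c1ccc(O)cc1)c1ccc(O)cc1O | intermediate
8 | isoliquiritigenin triacetate | CC(=O)Oc1ccc(/C=C/C(=O)c2ccc(OC(C)=O)cc2OC(C)=O)cc1 | intermediate
9 | benzyl (4S*,5S*)-4-(2,4-diacetoxybenzoyl)-2,5-bis(4-acetoxyphenyl)-4,5-dihydrofuran-3-carboxylate (trans, racemic) | O=C(OCc1ccccc1)C=1[C@H](C(=O)c2ccc(OC(C)=O)cc2OC(C)=O)[C@@H](c2ccc(OC(C)=O)cc2)OC=1c1ccc(OC(C)=O)cc1 | intermediate
10 | benzyl (2R*,3S*,4S*,5S*)-4-(2,4-diacetoxybenzoyl)-2,5-bis(4-acetoxyphenyl)oxolane-3-carboxylate (racemic) | O=C(OCc1ccccc1)[C@H]1[C@H](C(=O)c2ccc(OC(C)=O)cc2OC(C)=O)[C@@H](c2ccc(OC(C)=O)cc2)O[C@H]1c1ccc(OC(C)=O)cc1 | intermediate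
11 | (2R*,3S*,4S*,5S*)-4-(2,4-diacetoxybenzoyl)-2,5-bis(4-acetoxyphenyl)oxolane-3-carboxylic acid (racemic) | O=C(O)[C@H]1[C@H](C(=O)c2ccc(OC(C)=O)cc2OC(C)=O)[C@@H](c2ccc(OC(C)=O)cc2)O[C@H]1c1ccc(OC(C)=O)cc1 | intermediate
12 | 4-bromoresorcinol | Oc1ccc(Br)c(O)c1 | starting material
13 | 1-bromo-2,4-bis(benzyloxy)benzene | Brc1ccc(OCc2ccccc2)cc1OCc1ccccc1 | intermediate
14 | (2R*,3S*,4S*,5S*)-4-(2,4-diacetoxybenzoyl)-2,5-bis(4-acetoxyphenyl)oxolane-3-carbonyl chloride (not isolated) | O=C(Cl)[C@H]1[C@H](C(=O)c2ccc(OC(C)=O)cc2OC(C)=O)[C@@H](c2ccc(OC(C)=O)cc2)O[C@H]1c1ccc(OC(C)=O)cc1 | intermediate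
15 | [2,4-bis(benzyloxy)phenyl]lithium (not isolated) | [Li]c1ccc(OCc2ccccc2)cc1OCc1ccccc1 | intermediate
16 | [2,4-bis(benzyloxy)phenyl]zinc chloride (not isolated) | Cl[Zn]c1ccc(OCc2ccccc2)cc1OCc1ccccc1 | intermediate
17 | (2R*,3S*,4S*,5S*)-3-[2,4-bis(benzyloxy)benzoyl]-4-(2,4-diacetoxybenzoyl)-2,5-bis(4-acetoxyphenyl)oxolane (racemic) | O=C(c1ccc(OCc2ccccc2)cc1OCc1ccccc1)[C@H]1[C@H](C(=O)c2ccc(OC(C)=O)cc2OC(C)=O)[C@@H](c2ccc(OC(C)=O)cc2)O[C@H]1c1ccc(OC(C)=O)cc1 | intermediate
18 | (2R*,3R*,4S*,5S*)-3-[2,4-bis(benzyloxy)benzoyl]-4-(2,4-dihydroxybenzoyl)-2,5-bis(4-hydroxyphenyl)oxolane (racemic) | O=C(c1ccc(OCc2ccccc2)cc1OCc1ccccc1)[C@@H]1[C@H](C(=O)c2ccc(O)cc2O)[C@@H](c2ccc(O)cc2)O[C@H]1c1ccc(O)cc1 | intermediate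
19 | [(2R,3R,4S,5S)-2,5-bis(4-hydroxyphenyl)oxolane-3,4-diyl]bis[(2,4-dihydroxyphenyl)methanone] (meso; CNP0237262.1) | O=C(c1ccc(O)cc1O)[C@@H]1[C@H](C(=O)c2ccc(O)cc2O)[C@@H](c2ccc(O)cc2)O[C@H]1c1ccc(O)cc1 | target

**Step count**
Total: 10 steps. Longest linear sequence: 8 steps (steps 2, 3, 4, 5, 6, 8, 9, 10, from 5 and 6 to 19).

**Steps most likely to fail**

Step 4. The electrophilic radical may add too slowly to the acceptor-substituted alkene, so that the keto ester is consumed by self-coupling, or the dihydrofuran may be dehydrogenated further to the furan by excess oxidant. The fallback is a two-electron route from 4 and 8 back to 9. Keto ester 4 would be brominated with N-bromosuccinimide to benzyl 3-(4-acetoxyphenyl)-2-bromo-3-oxopropanoate F1. Its enolate (K2CO3, MeCN, rt) would add to the beta-carbon of chalcone 8 and close by displacement of bromide (Michael-initiated ring closure) to the donor–acceptor cyclopropane benzyl 1-(4-acetoxybenzoyl)-2-(2,4-diacetoxybenzoyl)-3-(4-acetoxyphenyl)cyclopropane-1-carboxylate F2 (2,3-trans). A Lewis-acid-promoted Cloke–Wilson ring expansion (Sc(OTf)3, 1,2-dichloroethane, 60 °C) would break the bond between the doubly acceptor-substituted carbon and the aryl-bearing carbon and close the ketone enolate oxygen onto the benzylic carbon, giving the trans dihydrofuran 9.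

Step 5. Hydride may be delivered to the other face of C2 (giving 2,5-trans aryl groups), protonation of the deactivated enol ether may stall, or the aryl ketone may be reduced competitively. The fallback replaces the stepwise ionic reduction by a directed syn hydrogenation of 9 with the iridium complex [Ir(cod)(PCy3)(py)]PF6 under H2 in CH2Cl2. The C4 ketone oxygen should bind the metal and guide both hydrogens to C2=C3 from its own face, which is the face opposite the C5 aryl group. This gives the same 2,3-cis, 2,5-cis ester 10 directly, with the benzyl ester and acetates untouched; no new compound is involved.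

Step 9. The equilibrium may rest on the side of the 2,3-cis epimer, or prolonged enolisation may lead to beta-elimination of the ring oxygen and fragmentation. The fallback switches from thermodynamic to kinetic control and runs from 17 to 18. Brief methanolysis of 17 at 0 °C (K2CO3, MeOH) should remove the acetates before any C–H exchange and give the 2,3-cis tetraphenol (2R*,3S*,4S*,5S*)-3-[2,4-bis(benzyloxy)benzoyl]-4-(2,4-dihydroxybenzoyl)-2,5-bis(4-hydroxyphenyl)oxolane F3. Excess LiN(SiMe3)2 in THF at −78 °C would convert it into the pentalithium salt with the C3 enolate F4; C4 is not enolised because its ketone is conjugated to phenoxide. Irreversible protonation at −78 °C with a hindered acid (2,6-di-tert-butylphenol) would then give 18. The reasoning is that an unfavourable equilibrium would itself show the C4 aroyl group to be the more demanding neighbour, so the proton should enter anti to it and leave the C3 aroyl group cis to it.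

**Further compounds**
F1 | step 4 | benzyl 3-(4-acetoxyphenyl)-2-bromo-3-oxopropanoate | CC(=O)Oc1ccc(cc1)C(=O)C(Br)C(=O)OCc1ccccc1
F2 | step 4 | benzyl 1-(4-acetoxybenzoyl)-2-(2,4-diacetoxybenzoyl)-3-(4-acetoxyphenyl)cyclopropane-1-carboxylate (2,3-trans, racemic) | CC(=O)Oc1ccc(cc1)C(=O)C1(C(=O)OCc2ccccc2)[C@@H](C(=O)c2ccc(OC(C)=O)cc2OC(C)=O)[C@@H]1c1ccc(OC(C)=O)cc1
F0 | step 5 | none | none
F3 | step 9 | (2R*,3S*,4S*,5S*)-3-[2,4-bis(benzyloxy)benzoyl]-4-(2,4-dihydroxybenzoyl)-2,5-bis(4-hydroxyphenyl)oxolane (C3 epimer of 18) | O=C(c1ccc(OCc2ccccc2)cc1OCc1ccccc1)[C@H]1[C@H](C(=O)c2ccc(O)cc2O)[C@@H](c2ccc(O)cc2)O[C@H]1c1ccc(O)cc1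
F4 | step 9 | pentalithium salt of F3 with the C3 enolate | [Li+].[Li+].[Li+].[Li+].[Li+].[O-]C(c1ccc(OCc2ccccc2)cc1OCc1ccccc1)=C1[C@H](C(=O)c2ccc([O-])cc2[O-])[C@@H](c2ccc([O-])cc2)O[C@H]1c1ccc([O-])cc1
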